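**Strategy.** Atoms are numbered as in bisabolane (ring C1–C6, chain C7–C11). The plan rests on cutting the O–C11 bond of the bromotetrahydropyran: its anti O–C11(CH3)2/C10–Br pair is the imprint of Br+ and oxygen adding across a prenyl double bond. The key step, a bromonium-triggered 6-endo etherification, closes this last ring and sets C10 in one operation, exploiting the cis disposition of the C7 hydroxyl and the C8 side arm on the 2-oxabicyclo[3.2.2]nonane. Its precursor is a bicyclic tertiary alcohol with a free prenyl group, assembled from 5-methylfurfural, isoprene and 2-methyl-2-butene via a furan-to-(Z)-enol-acetate cleavage, a chelation-controlled Diels–Alder reaction and a transannular epoxide opening.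

Key step: step 9

Remark: in this numbering C1 bears CH3 and the ether bridge, C2 the OH, C4 the side chain, C5 the OAc, C7 a CH3 and the pyran oxygen, C8 the ether bridge, C10 the Br and C11 the gem-dimethyl group. The target is (1R,2R,4R,5S,7S,8S,10S).

Step 1
Reactants: 1 5-methylfurfural; 2 allyltributylstannane
Product: 3 (1S)-1-(5-methylfuran-2-yl)but-3-en-1-ol
Conditions: (S)-BINOL (10 mol %), Ti(OiPr)4 (10 mol %), 4 Å MS, CH2Cl2, −20 °C; aq. NaHCO3
Reagents that add atoms: none
Why: Keck asymmetric allylation: the chiral BINOL–titanium Lewis acid activates the aldehyde and the allylstannane attacks one carbonyl face, which should set the (S)-carbinol centre (the future C8) with high enantioselectivity, as is usual for aryl and furyl aldehydes.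

Step 2
Reactants: 3 (1S)-1-(5-methylfuran-2-yl)but-3-en-1-ol
Product: 4 2-[(1S)-1-[(4-methoxyphenyl)methoxy]but-3-en-1-yl]-5-methylfuran
Conditions: NaH, Bu4NI (cat.), THF/DMF, 0 °C → rt
Reagents that add atoms: 4-methoxybenzyl chloride (PMBCl), COc1ccc(CCl)cc1
Why: Williamson etherification of the sodium alkoxide; the PMB ether prevents the hydroxyl from trapping the furan oxidation product (Achmatowicz-type pyranone) and later serves as the chelating group of step 4, and no stereocentre is touched.

Step 3
Reactants: 4 2-[(1S)-1-[(4-methoxyphenyl)methoxy]but-3-en-1-yl]-5-methylfuran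
Product: 6 (1Z,4S)-4-[(4-methoxyphenyl)methoxy]-3-oxohepta-1,6-dien-1-yl acetate, via furan endoperoxide 5 (not isolated)
Conditions: O2, tetraphenylporphyrin (cat.), hν (visible), CH2Cl2, −78 °C; then dark, −78 °C → rt
Reagents that add atoms: dioxygen, O=O
Why: [4+2] Cycloaddition of singlet oxygen to the 2,5-dialkylfuran followed by the known thermal Baeyer–Villiger-type (Criegee) rearrangement of furan endoperoxides to cis-enol esters: a ring C–C bond is cleaved as the vinyl carbon migrates to oxygen from the more electron-rich, methyl-bearing bridgehead, which becomes the acetate carbonyl, the ring dictates the Z geometry, both endoperoxide diastereomers converge on 6 and the monosubstituted alkene is inert to singlet oxygen.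

Step 4
Reactants: 6 (1Z,4S)-4-[(4-methoxyphenyl)methoxy]-3-oxohepta-1,6-dien-1-yl acetate; 7 isoprene
Product: 8 (1S,6R)-6-[(2S)-2-[(4-methoxyphenyl)methoxy]pent-4-enoyl]-3-methylcyclohex-3-en-1-yl acetate
Conditions: MgBr2·OEt2 (1.5 equiv), isoprene in excess, CH2Cl2, −20 °C → rt; aq. NaHCO3
Reagents that add atoms: none
Why: Chelation-controlled Diels–Alder reaction: MgBr2 holds the ketone and the α-PMB ether in a planar five-membered chelate with the enone s-cis, so isoprene should add to the face anti to the allyl arm (this sets C4 relative to C8), the "para" rule puts the ring methyl 1,4 to the acyl-bearing carbon, and suprafacial addition to the Z alkene makes the C5 acetoxy group cis to the acyl group.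

Step 5
Reactants: 8 (1S,6R)-6-[(2S)-2-[(4-methoxyphenyl)methoxy]pent-4-enoyl]-3-methylcyclohex-3-en-1-yl acetate
Product: 9 (1S,6R)-6-[(2S)-2-hydroxypent-4-enoyl]-3-methylcyclohex-3-en-1-yl acetate
Conditions: DDQ, CH2Cl2/pH 7 buffer, 0 °C → rt
Reagents that add atoms: none
Why: Oxidative cleavage of the PMB ether by DDQ (hydride abstraction, hydrolysis of the oxocarbenium ion) under neutral conditions that spare the β-acetoxy ketone, its two epimerisable α-centres and both alkenes.

Step 6
Reactants: 9 (1S,6R)-6-[(2S)-2-hydroxypent-4-enoyl]-3-methylcyclohex-3-en-1-yl acetate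
Product: 11 (1R,3S,5R,6S,8R)-8-hydroxy-1-methyl-4-oxo-3-(prop-2-en-1-yl)-2-oxabicyclo[3.2.2]nonan-6-yl acetate, via ring epoxide 10 (not isolated)
Conditions: mCPBA (1.05 equiv), NaHCO3, CH2Cl2, 0 °C; filter, evaporate; HFIP, 0 °C → rt
Reagents that add atoms: meta-chloroperoxybenzoic acid (mCPBA), OOC(=O)c1cccc(Cl)c1
Why: Prilezhaev epoxidation of the electron-rich trisubstituted ring alkene (the terminal alkene is far slower) from the face anti to the cis C4/C5 substituents, then HFIP-promoted transannular opening of the epoxide at its tertiary carbon C1 by the C8 hydroxyl with inversion (the one-carbon homologue of the α-terpineol oxide to 2-hydroxy-1,8-cineole cyclisation), which sets C1 and leaves the C2 hydroxyl trans to the new ether bridge; C7 is kept as a ketone so that no tertiary hydroxyl can compete.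

Step 7
Reactants: 11 (1R,3S,5R,6S,8R)-8-hydroxy-1-methyl-4-oxo-3-(prop-2-en-1-yl)-2-oxabicyclo[3.2.2]nonan-6-yl acetate
Product: 12 (1R,3S,4S,5R,6S,8R)-4,8-dihydroxy-1,4-dimethyl-3-(prop-2-en-1-yl)-2-oxabicyclo[3.2.2]nonan-6-yl acetate
Conditions: MeMgBr (3 equiv), CeCl3 (3 equiv), THF, −78 °C; aq. NH4Cl at −78 °C
Reagents that add atoms: methylmagnesium bromide, C[Mg]Br
Why: Organocerium 1,2-addition, non-basic and selective for the ketone over the acetate at −78 °C (cold quench to avoid acyl migration to the new alkoxide); the methyl group should enter the bridge ketone from the face turned away from the C8 allyl arm and the C5 acetoxy group, which places the C7 hydroxyl cis to the allyl arm.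

Step 8
Reactants: 12 (1R,3S,4S,5R,6S,8R)-4,8-dihydroxy-1,4-dimethyl-3-(prop-2-en-1-yl)-2-oxabicyclo[3.2.2]nonan-6-yl acetate; 13 2-methyl-2-butene (excess)
Product: 14 (1R,3S,4S,5R,6S,8R)-4,8-dihydroxy-1,4-dimethyl-3-(3-methylbut-2-en-1-yl)-2-oxabicyclo[3.2.2]nonan-6-yl acetate
Conditions: second-generation Grubbs catalyst RuCl2(=CHPh)(PCy3)(H2IMes) (5 mol %), CH2Cl2, 40 °C
Reagents that add atoms: none
Why: Olefin cross-metathesis: the terminal alkene exchanges its methylene for the isopropylidene unit of 2-methyl-2-butene (propene is lost), turning the allyl arm, kept until now so that step 6 could tell the two alkenes apart, into the prenyl group; the hindered hydroxyls and the acetate are tolerated.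

Step 9
Reactants: 14 (1R,3S,4S,5R,6S,8R)-4,8-dihydroxy-1,4-dimethyl-3-(3-methylbut-2-en-1-yl)-2-oxabicyclo[3.2.2]nonan-6-yl acetate
Product: 15 (1R,2R,4R,5S,7S,8S,10S)-10-bromo-1,8:7,11-diepoxy-2-hydroxybisabolan-5-yl acetate (CNP0247588.2)
Conditions: NBS (1.2 equiv), HFIP, 4 Å MS, 0 °C, dark
Reagents that add atoms: N-bromosuccinimide (NBS), O=C1CCC(=O)N1Br
Why: NBS, activated by hydrogen bonding in HFIP, transfers Br+ reversibly to the only alkene (C10=C11), and the bromiranium ion is opened at its tertiary carbon C11 by the C7 hydroxyl anti to bromine, succinimide taking up the proton. The closest known reaction type is the biomimetic bromoetherification used for the 3-bromo-2,2,6-trimethyltetrahydropyran rings of Laurencia terpenoids. The pyran closes in the 6-endo mode (endo with respect to the three-membered bromiranium ring), a Markovnikov closure favoured by the gem-dimethyl terminus and the ionising, non-nucleophilic solvent over 5-exo attack at C10. The new stereocentre C10 is controlled by the substrate: in the chair-like transition state the forming ring carries the C7 methyl axial, the C7–C4 bond equatorial and the C–Br bond equatorial and anti to the incoming oxygen, so bromine should end cis to the C7 methyl group as in the target, and because Br+ transfer is reversible both alkene faces funnel through this lowest chair. The step needs 6-endo over 5-exo selectivity and one alkene face: the first is secured by the tertiary C11, the second by the cis arrangement of hydroxyl and prenyl arm on the rigid bicycle, while the C2 hydroxyl on the opposite bridge cannot reach the alkene and the acetate is inert.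

**Compound list**

1 | 5-methylfurfural | Cc1ccc(C=O)o1 | starting material
2 | allyltributylstannane | C=CC[Sn](CCCC)(CCCC)CCCC | starting material
3 | (1S)-1-(5-methylfuran-2-yl)but-3-en-1-ol | Cc1ccc([C@@H](O)CC=C)o1 | intermediate
4 | 2-[(1S)-1-[(4-methoxyphenyl)methoxy]but-3-en-1-yl]-5-methylfuran | Cc1ccc([C@@H](OCc2ccc(OC)cc2)CC=C)o1 | intermediate
5 | 1-[(1S)-1-[(4-methoxyphenyl)methoxy]but-3-en-1-yl]-4-methyl-2,3,7-trioxabicyclo[2.2.1]hept-5-ene (furan endoperoxide, both bridgehead diastereomers) | CC12C=CC(OO1)(O2)[C@@H](OCc3ccc(OC)cc3)CC=C | intermediate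
6 | (1Z,4S)-4-[(4-methoxyphenyl)methoxy]-3-oxohepta-1,6-dien-1-yl acetate | CC(=O)O/C=C\C(=O)[C@@H](OCc1ccc(OC)cc1)CC=C | intermediate
7 | isoprene | C=CC(C)=C | starting material
8 | (1S,6R)-6-[(2S)-2-[(4-methoxyphenyl)methoxy]pent-4-enoyl]-3-methylcyclohex-3-en-1-yl acetate | CC(=O)O[C@H]1CC(C)=CC[C@H]1C(=O)[C@@H](OCc2ccc(OC)cc2)CC=C | intermediate
9 | (1S,6R)-6-[(2S)-2-hydroxypent-4-enoyl]-3-methylcyclohex-3-en-1-yl acetate | CC(=O)O[C@H]1CC(C)=CC[C@H]1C(=O)[C@@H](O)CC=C | intermediate
10 | (1S,3S,4R,6R)-4-[(2S)-2-hydroxypent-4-enoyl]-1-methyl-7-oxabicyclo[4.1.0]heptan-3-yl acetate (epoxide anti to the acyl and acetoxy groups) | CC(=O)O[C@H]1C[C@]2(C)O[C@@H]2C[C@H]1C(=O)[C@@H](O)CC=C | intermediate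
11 | (1R,3S,5R,6S,8R)-8-hydroxy-1-methyl-4-oxo-3-(prop-2-en-1-yl)-2-oxabicyclo[3.2.2]nonan-6-yl acetate | CC(=O)O[C@H]1C[C@@]2(C)O[C@@H](CC=C)C(=O)[C@@H]1C[C@H]2O | intermediate
12 | (1R,3S,4S,5R,6S,8R)-4,8-dihydroxy-1,4-dimethyl-3-(prop-2-en-1-yl)-2-oxabicyclo[3.2.2]nonan-6-yl acetate | CC(=O)O[C@H]1C[C@@]2(C)O[C@@H](CC=C)[C@](O)(C)[C@@H]1C[C@H]2O | intermediate
13 | 2-methyl-2-butene | CC=C(C)C | starting material
14 | (1R,3S,4S,5R,6S,8R)-4,8-dihydroxy-1,4-dimethyl-3-(3-methylbut-2-en-1-yl)-2-oxabicyclo[3.2.2]nonan-6-yl acetate | CC(=O)O[C@H]1C[C@@]2(C)O[C@@H](CC=C(C)C)[C@](O)(C)[C@@H]1C[C@H]2O | intermediate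
15 | (1R,2R,4R,5S,7S,8S,10S)-10-bromo-1,8:7,11-diepoxy-2-hydroxybisabolan-5-yl acetate (CNP0247588.2) | CC(=O)O[C@H]1C[C@@]2(C)O[C@H]3C[C@H](Br)C(C)(C)O[C@@]3(C)[C@@H]1C[C@H]2O | target

Total step count: 9. Longest linear sequence: 9 steps (from 5-methylfurfural).

**Steps most likely to fail**

Step 6. In the epoxide opening the axial C5 acetate, 1,3-diaxial to C1, may take part as a neighbouring group (dioxanylium ion, then acyl-scrambled diols), or the hydroxyl may attack C2 (2-oxabicyclo[3.3.1]nonane) instead of closing the seven-membered ether. The fallback removes the participating group before the cyclisation and returns the acetate through 1,3-diol chemistry. It sets out from 9, which is epoxidised as in step 6, but 10 is isolated. Me3SnOH (ClCH2CH2Cl, 60 °C) should cleave the acetate under neutral conditions to the de-acetylated epoxide F1. HFIP should then close the bridge to the bicyclic keto diol F2, since a free C5 hydroxyl cannot reach C1. MeMgBr/CeCl3 should give the triol F3. Trimethyl orthoacetate (1.1 equiv)/CSA should tie the syn C5/C7 diol as the cyclic orthoacetate F4. Mild aqueous acid followed by a trace of DBU (acyl equilibration) should leave the acetyl group on the secondary C5 oxygen, which is compound 12, where the route is rejoined.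

Step 3. The endoperoxide may decompose unselectively (migration from the wrong bridgehead, cis-diacyl epoxide formation, peroxide oligomers). The fallback moves the Baeyer–Villiger oxidation behind the cycloaddition. From 4, photooxygenation at −78 °C quenched with Me2S should give the cis-enedione F5. A MgBr2-chelation Diels–Alder reaction with isoprene, in which the chelated α-alkoxy ketone is the activating carbonyl, should give the acetyl cyclohexene F6. Baeyer–Villiger oxidation of its less hindered methyl ketone with bis(trimethylsilyl) peroxide/TMSOTf, which spares alkenes and lets the ring carbon migrate with retention, returns to the route at 8.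

Step 9. 5-exo capture of the bromiranium ion at C10 by the hindered tertiary hydroxyl may outrun 6-endo capture at C11. The fallback replaces direct 6-endo closure by ring expansion. From 14, NBS in CH2Cl2 is allowed to give the tetrahydrofuran tertiary bromide F7. Warming with ZnBr2 (cat.) in HFIP should ionise it to the bicyclic oxonium ion, and bromide returning at C10 with inversion expands the ring to the more stable secondary bromide 15. This is the known ring expansion of 2-(α-haloalkyl)tetrahydrofurans to 3-halotetrahydropyrans, and the pyran is still the last ring formed.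

**Further compounds**

F1 | step 6 | de-acetylated epoxide: 3-hydroxy analogue of 10, all stereocentres as in 10 | O[C@H]1C[C@]2(C)O[C@@H]2C[C@H]1C(=O)[C@@H](O)CC=C
F2 | step 6 | (1R,3S,5R,6S,8R)-6,8-dihydroxy-1-methyl-3-(prop-2-en-1-yl)-2-oxabicyclo[3.2.2]nonan-4-one | O[C@H]1C[C@@]2(C)O[C@@H](CC=C)C(=O)[C@@H]1C[C@H]2O
F3 | step 6 | (1R,3S,4S,5R,6S,8R)-1,4-dimethyl-3-(prop-2-en-1-yl)-2-oxabicyclo[3.2.2]nonane-4,6,8-triol | O[C@H]1C[C@@]2(C)O[C@@H](CC=C)[C@](O)(C)[C@@H]1C[C@H]2O
F4 | step 6 | cyclic methyl orthoacetate of F3 bridging the C5 and C7 oxygens (orthoester carbon unassigned) | COC1(C)O[C@H]2C[C@@]3(C)O[C@@H](CC=C)[C@](O1)(C)[C@@H]2C[C@H]3O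
F5 | step 3 | (3Z,6S)-6-[(4-methoxyphenyl)methoxy]nona-3,8-diene-2,5-dione | CC(=O)/C=C\C(=O)[C@@H](OCc1ccc(OC)cc1)CC=C
F6 | step 3 | (2S)-1-[(1R,6S)-6-acetyl-4-methylcyclohex-3-en-1-yl]-2-[(4-methoxyphenyl)methoxy]pent-4-en-1-one | CC(=O)[C@H]1CC(C)=CC[C@H]1C(=O)[C@@H](OCc2ccc(OC)cc2)CC=C
F7 | step 9 | tetrahydrofuran isomer of 15: C7–O–C10 ring carrying a 2-bromopropan-2-yl group at C10 | CC(=O)O[C@H]1C[C@@]2(C)O[C@H]3C[C@H](C(C)(C)Br)O[C@@]3(C)[C@@H]1C[C@H]2O
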